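The runs were generated by integration for an exercise; noise was put on by code.

If substrate and target stand in rapid balance while something drains both, their ratio holds still as they sink, and the cedar run, with twice the substrate of the flask, can show this.

| flask | substrate | catalyst | remark | time |
|---|---|---|---|---|
| cedar | 0.34 M | 3.4 mM | run made earlier |  |
| flask | 0.17 M | 3.4 mM |  | 40 h |

- cedar (time / h: target / %, substrate / %): 3.00: 62.2, 29.4; 6.00: 58.3, 27.1; 10.0: 54.9, 25.1; 12.0: 53.1, 24.2

(each reading ± 0.3 percentage points)

* the best time, 40 h at the latest, for target
* the amount of target, in percent of the substrate charged, at that time
* earliest time at which at least nineteen twentieths of that best amount are there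
* latest time at which they still are



Does the cedar run hold such a ratio? Target over substrate reads 2.12 at 3.00 h and 2.19 at 12.0 h, while target sinks from 62.2 % to 53.1 %. The first value is carried on as the standing ratio, the amount of target per amount of substrate while the two are in balance (a pre-equilibrium).

Does the smaller charge change the percentages? This reckoning takes each step as first order in substrate; the catalyst is the same, so the flask should follow the cedar percentages.

How high is the top? Target falls between the first two cedar readings, so the top of the cedar run lies before 6.00 h, and no reading shows how far before. Target plus substrate loses 6.2 percentage points between those readings. Taken back one hour before the first reading, which is a guess at the time of the top and not a reading, that cedar sum stands near 93.7 %, and the standing ratio gives target near 63.6 %, the estimate for the flask as well.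

The forecast stands higher, with 66 % at 2.7 h and a window from 1.4 h to 6.5 h: “Target then peaks near 2.5–3 h at about 66%, roughly 0.69 of a pool near 96%.”

The flask gives 62.6 % at 2.10 h, with the window from 1.16 h to 5.01 h.

    substrate + catalyst ⇌ target + catalyst, rate k1*[substrate]*[catalyst] forward; the back reaction follows from the equilibrium constant (K = 2.09, k = 7.08 M⁻¹ min⁻¹)
    substrate ⇌ isomer of the product B (K = 0.200, k = 4.50 × 10⁻⁴ min⁻¹)
    substrate + catalyst ⇌ isomer of the product A + catalyst, rate k3*[substrate]*[catalyst] forward; the back reaction follows from the equilibrium constant (K = 2.49, k = 0.283 M⁻¹ min⁻¹)

At the best time of the flask, 30.0 % substrate times the standing ratio gives 63.6 % target, and the flask holds 62.6 %. The forward half-life of substrate is 0.48 h towards target against 12 h towards isomer of the product A. Target and substrate sink together in the flask as that isomer grows from 5.28 % at 2.10 h to 34.8 % at 40.0 h.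

In the neighbour flask with 0.0085 M of catalyst, 17.5 % substrate at 40.0 h and the standing ratio give 37.1 % target. The computed amount there is 36.6 %.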